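The rings are labelled as follows: ring A is the trioxygenated ring, ring B the para-phenylene, ring C the 1,2,3-trisubstituted ring with the single OH, and ring D the ortho-disubstituted ring. The target is an achiral 17-membered bis(bibenzyl) diether.
Both carbons of the CH2–CH2 bridge between ring B and ring C are benzylic, so this C–C bond is cut first. It is traced back to a CH2–SO2–CH2 unit in an 18-membered bis-benzylic sulfone, whose alpha protons are acidic enough for a Ramberg–Bäcklund reaction.
Further cuts are the two benzylic C–S bonds (sulfide plus dibromide), the ring D O–ring C aryl bond (SNAr), the ring A–ring D ethylene bridge (Wittig, then H2) and the ring A O–ring B aryl bond (SNAr).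
In the forward direction the A–O–B ether, the A–D bridge and the D–O–C ether give an open chain with an ester on ring B and an aldehyde on ring C. Reduction, bromination and sulfide closure make the 18-membered ring, and oxidation and SO2 loss contract it to 17 members. Hydrogenation and demethylation finish the route.
The target has no stereocentre, and both alkene geometries that arise on the way are erased by hydrogenation.

Key step: step 10

Remark: both stilbene intermediates may form as E/Z mixtures. The E isomers are drawn, and either isomer gives the same product on hydrogenation. The bromination in the key step is drawn at the ring C benzylic carbon; the other regioisomer would collapse to the same episulfone.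

Step 1
Reactants: 1 3-hydroxy-4,5-dimethoxybenzaldehyde; 2 methyl 4-fluorobenzoate
Product: 3 methyl 4-(5-formyl-2,3-dimethoxyphenoxy)benzoate
Conditions: K2CO3, DMSO, 120 °C
Reagents that add atoms: none
Why: In this nucleophilic aromatic substitution the para ester stabilises the Meisenheimer adduct formed by the phenoxide of 1, and using an ester rather than an aldehyde on ring B leaves the ring A formyl group as the only Wittig acceptor.

Step 2
Reactants: 4 2-hydroxybenzyl alcohol
Product: 5 (2-hydroxybenzyl)triphenylphosphonium bromide
Conditions: PPh3·HBr, MeCN, reflux
Reagents that add atoms: triphenylphosphine hydrobromide, Br.c1ccc(cc1)P(c1ccccc1)c1ccccc1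
Why: Acid-promoted ionisation of the ortho-hydroxybenzylic alcohol and capture of the cation by PPh3 is the standard one-step phosphonium salt synthesis and needs no phenol protection.

Step 3
Reactants: 5 (2-hydroxybenzyl)triphenylphosphonium bromide; 3 methyl 4-(5-formyl-2,3-dimethoxyphenoxy)benzoate
Product: 7 methyl 4-{5-[2-(2-hydroxyphenyl)ethenyl]-2,3-dimethoxyphenoxy}benzoate (E isomer drawn; Z isomer carried along), via ylide phenoxide 6 (not isolated)
Conditions: NaN(SiMe3)2 (2.1 equiv), THF, 0 °C; then 3, 0 °C to rt
Reagents that add atoms: none
Why: In this Wittig olefination two equivalents of base give the semistabilised benzylic ylide 6, which attacks the aldehyde far faster than the benzoate ester, and the alkene geometry does not matter because step 4 removes it.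

Step 4
Reactants: 7 methyl 4-{5-[2-(2-hydroxyphenyl)ethenyl]-2,3-dimethoxyphenoxy}benzoate
Product: 8 methyl 4-{5-[2-(2-hydroxyphenyl)ethyl]-2,3-dimethoxyphenoxy}benzoate
Conditions: H2 (1 atm), 10% Pd/C, EtOAc/MeOH, rt
Reagents that add atoms: none
Why: Heterogeneous catalytic hydrogenation saturates the stilbene C=C bond of both isomers and leaves the ester, the phenol and the aryl ethers untouched.

Step 5
Reactants: 8 methyl 4-{5-[2-(2-hydroxyphenyl)ethyl]-2,3-dimethoxyphenoxy}benzoate; 9 2-fluoro-3-methoxybenzaldehyde
Product: 10 methyl 4-[5-(2-{2-[2-formyl-6-methoxyphenoxy]phenyl}ethyl)-2,3-dimethoxyphenoxy]benzoate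
Conditions: Cs2CO3, DMF, 110 °C
Reagents that add atoms: none
Why: In this nucleophilic aromatic substitution the ortho formyl group of 9 activates the C–F bond toward the only free phenoxide in the molecule, that of ring D, so the second diaryl ether forms without any protecting group.

Step 6
Reactants: 10 methyl 4-[5-(2-{2-[2-formyl-6-methoxyphenoxy]phenyl}ethyl)-2,3-dimethoxyphenoxy]benzoate
Product: 11 open-chain diol with CH2OH on ring B (para to the ether O) and CH2OH on ring C (ortho to the ether O)
Conditions: LiAlH4, THF, 0 °C to rt
Reagents that add atoms: none
Why: Hydride reduction with LiAlH4 takes the ester and the aldehyde to primary benzylic alcohols in one operation, and the ethers are inert.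

Step 7
Reactants: 11 open-chain diol
Product: 12 open-chain bis(benzylic bromide) with CH2Br on ring B and CH2Br on ring C
Conditions: PBr3, CH2Cl2, 0 °C
Reagents that add atoms: phosphorus tribromide, BrP(Br)Br
Why: Alcohol-to-bromide exchange through phosphite esters followed by SN2 attack of bromide is routine for primary benzylic alcohols, and the mild temperature protects the electron-rich rings.

Step 8
Reactants: 12 open-chain bis(benzylic bromide)
Product: 13 thiacycle (eighteen-membered ring; ring B–CH2–S–CH2–ring C bridge; three OMe groups)
Conditions: Na2S·9H2O on Al2O3, CH2Cl2/EtOH 9:1, slow addition of 12, rt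
Reagents that add atoms: sodium sulfide, [Na+].[Na+].[S-2]
Why: Double SN2 thioetherification of two reactive benzylic bromides under pseudo-high dilution is the classical thiacyclophane closure, and here it forms a flexible, nearly strain-free 18-membered ring.

Step 9
Reactants: 13 thiacycle
Product: 15 cyclic bis-benzylic sulfone (eighteen-membered ring), via cyclic sulfoxide 14 (not isolated)
Conditions: mCPBA (2.2 equiv), CH2Cl2, 0 °C to rt
Reagents that add atoms: 3-chloroperoxybenzoic acid, OOC(=O)c1cccc(Cl)c1
Why: Electrophilic oxidation at sulfur by the peracid is much faster than any attack on the alkoxyarenes, so the sulfide passes through the sulfoxide to the sulfone cleanly.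

Step 10
Reactants: 15 cyclic bis-benzylic sulfone
Product: 18 macrocyclic stilbene trimethyl ether (seventeen-membered ring; E isomer drawn), via alpha-bromo sulfone 16 (not isolated), via trans-episulfone 17 (not isolated)
Conditions: KOH/Al2O3, CBr2F2, t-BuOH/CH2Cl2, 0 °C to rt
Reagents that add atoms: none
Why: This is the Ramberg–Bäcklund reaction in its one-flask variant with in situ halogenation: KOH on Al2O3 deprotonates one sulfonyl-flanked benzylic CH2 of 15, and the carbanion abstracts bromine from CBr2F2 to give alpha-bromo sulfone 16. Deprotonation at the other benzylic carbon then triggers a 1,3-elimination, a 3-exo-tet displacement of bromide that makes the new ring B–ring C C–C bond and closes the thiirane 1,1-dioxide ring of 17. Cheletropic loss of SO2 from 17 turns that bond into the C=C bond of 18, so the macrocycle is contracted from eighteen to seventeen members rather than closed end to end, in a unimolecular event that needs no dilution. The two carbon stereocentres of 17 are transient: base-mediated epimerisation favours the trans episulfone and hence the E alkene unless ring strain imposes Z, and none survives because step 11 removes the alkene. Site selectivity rests on acidity, since only the two CH2 groups next to sulfur are both benzylic and alpha to SO2, whereas the ring A–ring D bridge, the methyl ethers and the diaryl ethers do not respond to KOH. Elimination must follow monobromination before a second bromination occurs, which the high acidity of the remaining benzylic alpha proton and the heterogeneous base favour, and the sluggish CF2 released from CBr2F2 should spare the stilbene from cyclopropanation.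

Step 11
Reactants: 18 macrocyclic stilbene trimethyl ether
Product: 19 macrocyclic bis(bibenzyl) trimethyl ether (seventeen-membered ring; both bridges CH2–CH2)
Conditions: H2 (1 atm), 10% Pd/C, EtOAc, rt
Reagents that add atoms: none
Why: Catalytic hydrogenation of the disubstituted stilbene C=C bond converts either geometric isomer into the same saturated bridge without touching the aryl ethers.

Step 12
Reactants: 19 macrocyclic bis(bibenzyl) trimethyl ether
Product: 20 target CNP0290892.0 (ring A catechol and ring C phenol set free)
Conditions: BBr3 (6 equiv), CH2Cl2, −78 °C to rt; then H2O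
Reagents that add atoms: none
Why: In this Lewis acid ether cleavage BBr3 binds each methoxy oxygen and bromide attacks the methyl carbon by SN2, whereas the diaryl ethers offer no sp3 C–O carbon and survive.

Compound list
1 | 3-hydroxy-4,5-dimethoxybenzaldehyde | O=Cc1cc(O)c(OC)c(OC)c1 | starting material
2 | methyl 4-fluorobenzoate | COC(=O)c1ccc(F)cc1 | starting material
3 | methyl 4-(5-formyl-2,3-dimethoxyphenoxy)benzoate | COC(=O)c1ccc(cc1)Oc1cc(C=O)cc(OC)c1OC | intermediate
4 | 2-hydroxybenzyl alcohol | OCc1ccccc1O | starting material
5 | (2-hydroxybenzyl)triphenylphosphonium bromide | [Br-].Oc1ccccc1C[P+](c1ccccc1)(c1ccccc1)c1ccccc1 | intermediate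
6 | sodium 2-[(triphenylphosphoranylidene)methyl]phenolate (ylide phenoxide, not isolated) | [Na+].[O-]c1ccccc1C=P(c1ccccc1)(c1ccccc1)c1ccccc1 | intermediate
7 | methyl 4-{5-[2-(2-hydroxyphenyl)ethenyl]-2,3-dimethoxyphenoxy}benzoate (E drawn) | COC(=O)c1ccc(cc1)Oc1cc(/C=C/c2ccccc2O)cc(OC)c1OC | intermediate
8 | methyl 4-{5-[2-(2-hydroxyphenyl)ethyl]-2,3-dimethoxyphenoxy}benzoate | COC(=O)c1ccc(cc1)Oc1cc(CCc2ccccc2O)cc(OC)c1OC | intermediate
9 | 2-fluoro-3-methoxybenzaldehyde | O=Cc1cccc(OC)c1F | starting material
10 | methyl 4-[5-(2-{2-[2-formyl-6-methoxyphenoxy]phenyl}ethyl)-2,3-dimethoxyphenoxy]benzoate | COC(=O)c1ccc(cc1)Oc1cc(CCc2ccccc2Oc2c(C=O)cccc2OC)cc(OC)c1OC | intermediate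
11 | open-chain diol (ring B CH2OH, ring C CH2OH) | OCc1ccc(cc1)Oc1cc(CCc2ccccc2Oc2c(CO)cccc2OC)cc(OC)c1OC | intermediate
12 | open-chain bis(benzylic bromide) | BrCc1ccc(cc1)Oc1cc(CCc2ccccc2Oc2c(CBr)cccc2OC)cc(OC)c1OC | intermediate
13 | 18-membered thiacycle, trimethyl ether | COc1cc2cc(c1OC)Oc1ccc(cc1)CSCc1cccc(OC)c1Oc1ccccc1CC2 | intermediate
14 | 18-membered cyclic sulfoxide (racemic at sulfur, not isolated) | COc1cc2cc(c1OC)Oc1ccc(cc1)CS(=O)Cc1cccc(OC)c1Oc1ccccc1CC2 | intermediate
15 | 18-membered cyclic bis-benzylic sulfone, trimethyl ether | COc1cc2cc(c1OC)Oc1ccc(cc1)CS(=O)(=O)Cc1cccc(OC)c1Oc1ccccc1CC2 | intermediate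
16 | alpha-bromo sulfone, Br on the ring C benzylic carbon (racemic, not isolated) | COc1cc2cc(c1OC)Oc1ccc(cc1)CS(=O)(=O)C(Br)c1cccc(OC)c1Oc1ccccc1CC2 | intermediate
17 | trans-episulfone (thiirane 1,1-dioxide fused into the macrocycle; racemic, one enantiomer drawn, not isolated) | COc1cc2cc(c1OC)Oc1ccc(cc1)[C@@H]3[C@H](S3(=O)=O)c1cccc(OC)c1Oc1ccccc1CC2 | intermediate
18 | 17-membered macrocyclic stilbene, trimethyl ether (E drawn) | COc1cc2cc(c1OC)Oc1ccc(cc1)/C=C/c1cccc(OC)c1Oc1ccccc1CC2 | intermediate
19 | 17-membered macrocyclic bis(bibenzyl), trimethyl ether | COc1cc2cc(c1OC)Oc1ccc(cc1)CCc1cccc(OC)c1Oc1ccccc1CC2 | intermediate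
20 | CNP0290892.0 | Oc1cc2cc(c1O)Oc1ccc(cc1)CCc1cccc(O)c1Oc1ccccc1CC2 | target

Total step count: 12. Longest linear sequence: 11 steps (steps 1 and 3–12 from compound 1; equally steps 2–12 from compound 4).

Steps most likely to fail

Step 10. Three processes could erode the contraction:
- repeated bromination of the benzylic positions before the 1,3-elimination;
- a slow 3-exo-tet closure if the ring resists bringing the two benzylic carbons together;
- capture of the strained alkene by the carbene.

The fallback drops the carbanion chemistry and extrudes sulfur by a radical path. Thiacycle 13 is irradiated (medium-pressure Hg lamp, quartz) in P(OEt)3. C–S homolysis, removal of sulfur from the thiyl radical by the phosphite and recombination of the benzylic diradical should give the saturated bridge directly. This route sets out from 13, bypasses 15 and 18, and rejoins the route at 19. It makes no new compound (F0).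

Step 8. Intermolecular thioether formation may outrun ring closure and lead to oligomerisation. Solvolysis of the reactive para-aryloxybenzyl bromide may also consume material. The fallback replaces the irreversible closure by a reversible one.
- Dibromide 12 is heated with thiourea in EtOH to give the bis(isothiouronium) dibromide F1.
- Hydrolysis with aqueous NaOH under N2 followed by acidification gives the open-chain dithiol F2.
- Stirring F2 in dilute CH2Cl2/MeOH with Et3N under air gives the 19-membered cyclic disulfide F3. Under these conditions thiolate–disulfide exchange lets open oligomers re-equilibrate toward the monomeric ring.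
- Desulfurisation of the benzylic disulfide with P(NEt2)3 in toluene removes one sulfur atom and rejoins the route at 13.

Step 5. The ortho-alkyl phenoxide may add only slowly to a fluoroarene whose reacting carbon is flanked on both sides. At the temperature needed, loss of the ester methyl group to the phenoxide or degradation of the aldehyde may compete. The fallback changes the bond-forming mechanism to a copper-catalysed Ullmann-type C–O coupling. Phenol 8 is coupled with purchased 2-bromo-3-methoxybenzaldehyde (CuI, picolinic acid, K3PO4, DMSO, 90 °C), a system suited to hindered diaryl ethers. It sets out from 8 and rejoins the route at 10, and it makes no new compound (F0).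

Further compounds
F0 | step 10 | none | none
F1 | step 8 | open-chain bis(isothiouronium) dibromide | NC(=[NH2+])SCc1ccc(cc1)Oc1cc(CCc2ccccc2Oc2c(CSC(N)=[NH2+])cccc2OC)cc(OC)c1OC.[Br-].[Br-]
F2 | step 8 | open-chain bis(benzylic thiol) | SCc1ccc(cc1)Oc1cc(CCc2ccccc2Oc2c(CS)cccc2OC)cc(OC)c1OC
F3 | step 8 | 19-membered cyclic disulfide, trimethyl ether | COc1cc2cc(c1OC)Oc1ccc(cc1)CSSCc1cccc(OC)c1Oc1ccccc1CC2
F0 | step 5 | none | none
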